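Remark on the chemistry: germacrane numbering is used for every intermediate (C1 ketone, C2=C3, ring oxygen between C3 and C10, C4=C5 with methyl C15, C6 carbinol, C7, C8 lactone carbinol, C9, C10 with methyl C14, C11/C12/C13 lactone). The CIP label of C7 alternates with the group on O6 (S for free OH, R for silyl ether or ester) although its geometry never changes.

## The problem

The target is a ten-membered carbocycle (C1–C10) bridged twice. A 3(2H)-furanone ties C3 to C10 through oxygen, and a trans-fused α-methylene-γ-butyrolactone sits on C7/C8. Four ring stereocentres (C6, C7, C8, C10) and two epoxide carbons in the ester have to be made as one enantiomer. C10 is quaternary and separated from the others by the C9 methylene, so nothing in the molecule can control it and it is best bought. C7 and C8 are neighbours and can be set together, and C6 sits next to C7 and can be controlled by it. The epoxide centres lie outside the ring and need a reagent. The fragile groups are the methylene lactone (Michael acceptor, isomerised by base), the glycidic ester (acid, nucleophiles), the cross-conjugated dienone/enol ether (nucleophiles, light) and, in intermediates, any C6 carbonyl, which is a β-acyloxy carbonyl with an epimerisable C7. The feature that allows a late ring closure is that C6 is an allylic carbinol carbon bonded to the cis alkene carbon C5. C5–C6 is therefore the bond between an alkenyl metal and an aldehyde, and both the furanone (O, C10, C1, C2, C3) and the lactone (O, C8, C7, C11, C12) can be complete before it is formed.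

## Retrosynthesis

**Ester.** The C6–O acyl bond of 34 is cut first, giving alcohol 29 and (2S,3S)-epoxy acid 33. The glycidic ester tolerates neither the enolate chemistry nor the organometallic steps, so it goes on last. The forward step must acylate a hindered allylic alcohol without touching the methylene lactone. Acid 33 goes back through epoxy alcohol 32 and allylic alcohol 31 to angelic acid 30, and the epoxide centres come from a tartrate-controlled epoxidation.

**Methylene.** C13 is removed next: 29 comes from silyl ether 28, which comes from 25 and so from alcohol 24. Carrying the methylene through the ring closure would make H7 both α to the aldehyde and γ to an enoate, so it is introduced afterwards by a lactone-enolate Mannich reaction on the protected alcohol.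

**Ring (key cut).** C5–C6 of 24 is cut to give iodo aldehyde 23. The other ring bonds are poorer choices: C8–C9 and C9–C10 carry no activating function, C3–C4 would be an sp2–sp2 coupling at the most strained point, and closing through the furanone would be a transannular reaction. C5–C6 creates C6 as it closes, under the influence of C7. The forward reaction must be aldehyde-selective and non-basic.

**Furanone.** 23 comes from alcohol 22 and silyl ether 21. The furanone O–C3 bond of 21 is cut to α'-hydroxy ynone 20, which comes from diol 19. Cutting C1–C2 of 19 gives α-hydroxy aldehyde 14 and (Z)-iodoenyne 18. An aldehyde is chosen as the C1 electrophile, not an amide, because it reacts with the acetylide far faster than the lactone already present. 18 comes from iodoenal 17, iodo alcohol 16 and propargyl alcohol 15, the Z geometry being fixed by a chelated anti-carbomagnesiation.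

**Lactone.** 14 goes back through diol 13, silyl ether 12, alcohol 11 and acid 10 to lactone imide 9. Cutting the lactone C–O bond and C7–C8 gives aldol adduct 8, and hence imide 7 and aldehyde 4. An auxiliary-controlled syn aldol sets C7 and C8 absolutely, independent of the remote C10, and a syn aldol gives the trans lactone on closure. Imide 7 comes from oxazolidinone 5 and acid chloride 6.

**C10.** Aldehyde 4 comes from acetonide alcohol 3, triol 2 and (S)-citramalic acid 1, whose carbinol carbon becomes C10 with the correct configuration; its two carboxyls become C1 and C8.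

## Roads not taken

Alternative 1: This road cuts C6–C7 and lets an oxygen join C6 to C13, so that the carbocycle comes from ring contraction. The thirteen-membered enyne ether A1 is deprotonated at C6; a [2,3]-Wittig shift forms C6–C7, breaks O–C13, makes C11=C13 the exocyclic methylene and gives the ten-membered enynol A2.
- Merits: a thirteen-membered ether closes far more easily than a ten-membered carbocycle. The envelope transition state sets C6 and C7 together, and the methylene arrives without late enolate chemistry. On these two points it is better than the chosen plan.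
- Weak points: strong base acts on a substrate whose C13 protons are also allylic and α to oxygen (regiochemistry, [1,2]-shift). A triple bond and a cis alkene are forced into the ten-membered ring of A2. A2 still lacks both heterocycles, so ketal hydrolysis, furanone closure, oxidation at C12 and lactonisation follow under four kinds of protecting group.
- Comparison: the chosen plan has both heterocycles finished before closure, takes C7/C8 from an auxiliary-controlled aldol, and closes the ring under neutral conditions without protecting groups.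

Alternative 2: This road cuts the O–C10 bond of the furanone and keeps the carbocycle. Under a Lewis acid the C3 ketone oxygen of epoxy ketone A3 opens the trans C1–C10 epoxide at C10 with inversion; loss of a C2 proton gives the bridged enol ether A4, one oxidation short of the furanone.
- Merits: the bridge is formed stereospecifically, and the methylene lactone and the C6 oxygen are already present. The endgame is at least as short as the chosen one.
- Weak points: the ten-membered ring, the real problem, is left unsolved, since A3 itself needs a macrocyclisation. C10 is no longer bought but depends on the face selectivity of the epoxidation that precedes A3. The opening is a 5-endo attack at the far epoxide carbon, which needs cationic character at C10 and then competes with hydride shift, attack at C1 and transannular carbocyclisation, all beside an acid-sensitive methylene lactone.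
- Comparison: the chosen plan fixes C10 from the chiral pool and forms the furanone on an open chain where the 5-endo-dig addition has no competitor. It pays with more steps before the closure.

Alternative 3: This road cuts C2–C3 and C4–C5 together. Irradiation of cyclooctenone A5, whose C10 oxygen carries a 1-propynyl group, lets the C2=C5 enone add to the alkyne to give cyclobutene A6. A later electrocyclic opening would have to expand the ring by two carbons.
- Merits: two C–C bonds and two rings form in one step, and the five-atom tether gives the right regiochemistry. In bond economy it is the best of the four.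
- Weak points: an ynol ether on a tertiary alcohol is hard to make and acid-labile. The double bond of A6 starts at a ring-fusion carbon of an oxabicycle and is highly strained. The opening must deliver the cis C4=C5 alkene, and torquoselectivity in such a system cannot be predicted. Enone photochemistry adds side reactions, and the eight-membered ring carrying C6, C7, C8 and C10 is itself a substantial target.
- Comparison: the chosen plan uses only ground-state reactions and fixes the alkene geometry in a three-carbon building block. It gives up the step economy of the photochemical cascade.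

Key step: step 19

## Route

Step 1
Reactants: 1 (S)-citramalic acid [(2S)-2-hydroxy-2-methylbutanedioic acid]
Product: 2 (2S)-2-methylbutane-1,2,4-triol
Conditions: BH3·SMe2, B(OMe)3, THF, 0 °C to rt; then MeOH
Reagents that add atoms: none
Why: Borane reduction of both carboxylic acids (the protocol that converts malic acid into butane-1,2,4-triol); the quaternary carbinol carbon, the future C10, is not touched.

Step 2
Reactants: 2 (2S)-2-methylbutane-1,2,4-triol
Product: 3 2-[(4S)-2,2,4-trimethyl-1,3-dioxolan-4-yl]ethan-1-ol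
Conditions: 2,2-dimethoxypropane, acetone, TsOH (cat.), rt
Reagents that add atoms: 2,2-dimethoxypropane, COC(C)(C)OC
Why: Thermodynamic acetalisation; the five-membered dioxolane across the 1,2-diol is favoured over the six-membered acetal (which would carry an axial methyl), so the C8 hydroxyl stays free.

Step 3
Reactants: 3 2-[(4S)-2,2,4-trimethyl-1,3-dioxolan-4-yl]ethan-1-ol
Product: 4 2-[(4S)-2,2,4-trimethyl-1,3-dioxolan-4-yl]acetaldehyde
Conditions: (COCl)2, DMSO, CH2Cl2, −78 °C; Et3N, −78 to 0 °C
Reagents that add atoms: none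
Why: Swern oxidation; cold and non-acidic, so the acetonide is safe, and the volatile aldehyde is used at once.

Step 4
Reactants: 5 (4R)-4-benzyl-1,3-oxazolidin-2-one; 6 methyl 4-chloro-4-oxobutanoate
Product: 7 methyl 4-[(4R)-4-benzyl-2-oxo-1,3-oxazolidin-3-yl]-4-oxobutanoate
Conditions: n-BuLi, THF, −78 °C; then 6, −78 to 0 °C
Reagents that add atoms: none
Why: N-Acylation of the lithiated oxazolidinone by the acid chloride, the standard entry to Evans imides; the methyl ester is untouched at low temperature.

Step 5
Reactants: 7 methyl 4-[(4R)-4-benzyl-2-oxo-1,3-oxazolidin-3-yl]-4-oxobutanoate; 4 2-[(4S)-2,2,4-trimethyl-1,3-dioxolan-4-yl]acetaldehyde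
Product: 9 (4R)-4-benzyl-3-{[(2S,3R)-5-oxo-2-{[(4S)-2,2,4-trimethyl-1,3-dioxolan-4-yl]methyl}oxolan-3-yl]carbonyl}-1,3-oxazolidin-2-one, via syn-aldol hydroxy ester 8 (not isolated)
Conditions: Bu2BOTf, i-Pr2NEt, CH2Cl2, 0 °C; 4, −78 to 0 °C; pH 7 buffer, MeOH, H2O2, 0 °C; PPTS (cat.), CH2Cl2, rt
Reagents that add atoms: none
Why: Evans syn-aldol: the Z boron enolate of the imide (the ester is not enolised) adds through a chair Zimmerman–Traxler transition state on the face left open by the benzyl group of the (R)-auxiliary, setting C7 (R) and C8 (S) under reagent control regardless of the remote C10. The aldolate then closes onto the methyl ester (5-exo-trig lactonisation), and a syn aldol necessarily gives the trans-disubstituted lactone.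

Step 6
Reactants: 9 lactone imide
Product: 10 (2S,3R)-5-oxo-2-{[(4S)-2,2,4-trimethyl-1,3-dioxolan-4-yl]methyl}oxolane-3-carboxylic acid
Conditions: LiOH, H2O2, THF/H2O, 0 °C; Na2SO3; 1 M HCl to pH 3, 0 °C
Reagents that add atoms: hydrogen peroxide (as LiOOH), OO
Why: Hydroperoxide cleaves the exocyclic imide carbonyl selectively (standard auxiliary removal). Any lactone opened by hydroxide recloses on acidification because the γ-lactone is the only feasible ring, and the trans arrangement is also the thermodynamic one.

Step 7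
Reactants: 10 lactone acid
Product: 11 (4S,5S)-4-(hydroxymethyl)-5-{[(4S)-2,2,4-trimethyl-1,3-dioxolan-4-yl]methyl}oxolan-2-one
Conditions: BH3·SMe2, THF, 0 °C to rt; then MeOH
Reagents that add atoms: none
Why: Chemoselective borane reduction of a carboxylic acid beside a lactone, routine for paraconic acids; the acetonide is inert.

Step 8
Reactants: 11 hydroxymethyl lactone
Product: 12 (4S,5S)-4-({[tert-butyl(diphenyl)silyl]oxy}methyl)-5-{[(4S)-2,2,4-trimethyl-1,3-dioxolan-4-yl]methyl}oxolan-2-one
Conditions: TBDPSCl, imidazole, CH2Cl2, rt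
Reagents that add atoms: tert-butyl(chloro)diphenylsilane, CC(C)(C)[Si](Cl)(c1ccccc1)c1ccccc1
Why: Silylation of the primary alcohol; this silyl group survives the aqueous acid of step 9 and stops O6 from competing with O8 for the lactone carbonyl.

Step 9
Reactants: 12 silyl ether acetonide
Product: 13 (4S,5S)-4-({[tert-butyl(diphenyl)silyl]oxy}methyl)-5-[(2S)-2,3-dihydroxy-2-methylpropyl]oxolan-2-one
Conditions: AcOH/H2O (4:1), 40 °C
Reagents that add atoms: none
Why: Acid hydrolysis of the acetonide; silyl ether and lactone are stable, and neither freed hydroxyl can reach the lactone carbonyl in a ring smaller than seven.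

Step 10
Reactants: 13 diol
Product: 14 (2S)-3-[(2S,3S)-3-({[tert-butyl(diphenyl)silyl]oxy}methyl)-5-oxooxolan-2-yl]-2-hydroxy-2-methylpropanal
Conditions: SO3·pyridine, DMSO, i-Pr2NEt, CH2Cl2, 0 °C
Reagents that add atoms: none
Why: Parikh–Doering oxidation of the primary alcohol; the tertiary hydroxyl cannot be oxidised, C10 has no α-hydrogen, and activated DMSO does not cleave the glycol. The aldehyde is used crude.

Step 11
Reactants: 15 propargyl alcohol (prop-2-yn-1-ol)
Product: 16 (2Z)-3-iodo-2-methylprop-2-en-1-ol
Conditions: MeMgBr, CuI (cat.), THF, −10 °C to rt; then I2, −20 to 0 °C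
Reagents that add atoms: methylmagnesium bromide, C[Mg]Br; iodine, II
Why: Copper-catalysed anti-carbomagnesiation of the propargylic alkoxide: methyl adds to C2 and magnesium ends on C3 in a five-membered chelate, cis to the CH2O group; iodinolysis with retention gives the Z iodide.

Step 12
Reactants: 16 (2Z)-3-iodo-2-methylprop-2-en-1-ol
Product: 17 (2Z)-3-iodo-2-methylprop-2-enal
Conditions: MnO2, CH2Cl2, rt, dark
Reagents that add atoms: none
Why: Allylic oxidation with MnO2; neutral heterogeneous conditions keep the Z geometry, and the aldehyde is used without chromatography.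

Step 13
Reactants: 17 (2Z)-3-iodo-2-methylprop-2-enal
Product: 18 (1Z)-1-iodo-2-methylbut-1-en-3-yne
Conditions: TMSCHN2, LDA, THF, −78 °C; then 17, −78 to 0 °C
Reagents that add atoms: trimethylsilyldiazomethane, C[Si](C)(C)C=[N+]=[N-]
Why: Colvin homologation: lithiated trimethylsilyldiazomethane adds 1,2 to the enal, loss of silanolate and N2 gives an alkylidene carbene, and 1,2-hydrogen shift gives the enyne. Unlike the basic-methanol variants it does not add methanol to enals, and the alkenyl iodide is not attacked at −78 °C.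

Step 14
Reactants: 14 α-hydroxy aldehyde; 18 (1Z)-1-iodo-2-methylbut-1-en-3-yne
Product: 19 (4S,5S)-4-({[tert-butyl(diphenyl)silyl]oxy}methyl)-5-[(2S,3RS,6Z)-2,3-dihydroxy-7-iodo-2,6-dimethylhept-6-en-4-yn-1-yl]oxolan-2-one
Conditions: 18 (3.3 equiv), LDA (3.0 equiv), THF, −78 °C; then 14, −78 to −40 °C; NH4Cl (aq)
Reagents that add atoms: none
Why: Addition of a lithium acetylide to an aldehyde; at −78 °C the aldehyde reacts far faster than the γ-lactone, one equivalent is spent on the tertiary hydroxyl, and no amide base is left to enolise the lactone. Both C1 epimers form, which is irrelevant because C1 is oxidised next.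

Step 15
Reactants: 19 propargylic diol
Product: 20 (4S,5S)-4-({[tert-butyl(diphenyl)silyl]oxy}methyl)-5-[(2S,6Z)-2-hydroxy-7-iodo-2,6-dimethyl-3-oxohept-6-en-4-yn-1-yl]oxolan-2-one
Conditions: IBX, DMSO, rt
Reagents that add atoms: none
Why: IBX oxidation of the secondary propargylic alcohol; IBX turns 1,2-diols into α-ketols without C–C cleavage and leaves the tertiary hydroxyl.

Step 16
Reactants: 20 α'-hydroxy ynone
Product: 21 (4S,5S)-4-({[tert-butyl(diphenyl)silyl]oxy}methyl)-5-({(2S)-5-[(1Z)-1-iodoprop-1-en-2-yl]-2-methyl-3-oxo-2,3-dihydrofuran-2-yl}methyl)oxolan-2-one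
Conditions: Ph3PAuCl (5 mol%), AgOTf (5 mol%), toluene, rt
Reagents that add atoms: none
Why: π-Acid-catalysed 5-endo-dig hydroalkoxylation (intramolecular oxa-Michael addition) of the α'-hydroxy ynone: the C10 hydroxyl adds to C3 of the alkyne activated by monovalent gold, and protodeauration gives the 3(2H)-furanone. No amine or alkoxide is present that could displace the vinylogous iodide or open the lactone.

Step 17
Reactants: 21 furanone silyl ether
Product: 22 (4S,5S)-4-(hydroxymethyl)-5-({(2S)-5-[(1Z)-1-iodoprop-1-en-2-yl]-2-methyl-3-oxo-2,3-dihydrofuran-2-yl}methyl)oxolan-2-one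
Conditions: HF·pyridine, pyridine/THF, 0 °C to rt
Reagents that add atoms: none
Why: Fluoride cleavage of the silyl ether under buffered acidic conditions, so a free C6 alkoxide that could translactonise is never present.

Step 18
Reactants: 22 primary alcohol
Product: 23 (2S,3R)-2-({(2S)-5-[(1Z)-1-iodoprop-1-en-2-yl]-2-methyl-3-oxo-2,3-dihydrofuran-2-yl}methyl)-5-oxooxolane-3-carbaldehyde
Conditions: Dess–Martin periodinane, NaHCO3, CH2Cl2, 0 °C
Reagents that add atoms: none
Why: Dess–Martin oxidation under bicarbonate buffer; the β-acyloxy aldehyde with its epimerisable C7 is not chromatographed and goes straight into step 19.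

Step 19
Reactants: 23 furanone (Z)-alkenyl iodide lactone aldehyde
Product: 24 (4Z,6S,7S,8S,10S)-6-hydroxy-1-oxo-3,10-epoxygermacra-2,4-dien-12,8-olide
Conditions: CrCl2 (8 equiv), NiCl2 (5 mol%), DMSO/THF (3:1), rt, slow addition of 23 (final 2 mM)
Reagents that add atoms: none
Why: Zerovalent nickel, formed from NiCl2 by CrCl2, inserts into the C5–I bond with retention of the cis geometry, and transmetalation to trivalent chromium gives an alkenylchromium species that adds to the aldehyde and to nothing else in 23. This is the Nozaki–Hiyama–Kishi reaction in its ring-closing form; the closest known cases are closures of nine- to twelve-membered carbocycles from iodoalkenyl aldehydes, and β-iodo enones are standard partners. The new C5–C6 bond closes the ten-membered carbocycle (equally the nine-membered oxacycle counted through the furanone oxygen) in an exo-trig mode, the carbonyl oxygen staying outside the ring. C6 is the only new stereocentre and is controlled by C7: the tether holds C8 gauche to the forming bond, so the alkenyl group should approach anti to the C7–C11 bond with H7 beside its trajectory (a Felkin–Anh arrangement), which leads to the 6S alcohol. The step needs aldehyde selectivity over ketone, lactone and enone, retention of the Z alkene and of C7, and ring closure over dimerisation; the non-basic, aldehyde-selective organochromium reagent, the neutral medium and high dilution should secure these, helped by the furanone and the trans-lactone, which leave only the C6–C7 end of the chain free to fold.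

Step 20
Reactants: 24 macrocyclic alcohol
Product: 25 (4Z,6S,7R,8S,10S)-1-oxo-6-(triethylsilyloxy)-3,10-epoxygermacra-2,4-dien-12,8-olide
Conditions: TESOTf, 2,6-lutidine, CH2Cl2, −78 °C
Reagents that add atoms: triethylsilyl trifluoromethanesulfonate, CC[Si](CC)(CC)OS(=O)(=O)C(F)(F)F
Why: Silylation of the hindered allylic alcohol with the silyl triflate; the ether blocks translactonisation to O6 during step 21 and is removable without base.

Step 21
Reactants: 25 silyl ether
Product: 28 (4Z,6S,7R,8S,10S)-1-oxo-6-(triethylsilyloxy)-3,10-epoxygermacra-2,4,11(13)-trien-12,8-olide, via Mannich base 26 (not isolated), via methiodide 27 (not isolated)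
Conditions: LDA, THF, −78 °C; CH2=NMe2+ I−, −78 °C to rt; MeI, MeOH, rt; NaHCO3 (aq), EtOAc
Reagents that add atoms: N,N-dimethylmethyleneiminium iodide (Eschenmoser's salt), C=[N+](C)C.[I-]
Why: Lactone-enolate Mannich reaction, quaternisation and E1cB elimination, the usual α-methylenation of γ-lactones: kinetic deprotonation should take the C11 methylene, the only ordinary α-CH2 in 25 (C10 is quaternary, C2 is vinylic), and the iminium salt traps the enolate at once; the C11 centre of 26 is lost again on elimination.

Step 22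
Reactants: 28 methylene lactone silyl ether
Product: 29 (4Z,6S,7S,8S,10S)-6-hydroxy-1-oxo-3,10-epoxygermacra-2,4,11(13)-trien-12,8-olide
Conditions: HF·pyridine, pyridine/THF, 0 °C
Reagents that add atoms: none
Why: Fluoride desilylation under non-basic conditions, which the methylene lactone and the furanone tolerate.

Step 23
Reactants: 30 angelic acid [(2Z)-2-methylbut-2-enoic acid]
Product: 31 (2Z)-2-methylbut-2-en-1-ol
Conditions: LiAlH4, Et2O, 0 °C
Reagents that add atoms: none
Why: Hydride reduction of the acid to the allylic alcohol; the Z geometry of the trisubstituted alkene is retained.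

Step 24
Reactants: 31 (2Z)-2-methylbut-2-en-1-ol
Product: 32 [(2R,3S)-2,3-dimethyloxiran-2-yl]methanol
Conditions: Ti(OiPr)4, D-(−)-diethyl tartrate, t-BuOOH, 4 Å MS, CH2Cl2, −20 °C
Reagents that add atoms: tert-butyl hydroperoxide, CC(C)(C)OO
Why: Sharpless asymmetric epoxidation: syn oxygen transfer in the titanium tartrate complex keeps C4 cis to the CH2OH group, and the D-(−)-tartrate delivers oxygen to the face that gives the (2R,3S) epoxy alcohol (the L-(+) ester gives the 2S series), i.e. the future (2S,3S) acid.

Step 25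
Reactants: 32 epoxy alcohol
Product: 33 (2S,3S)-2,3-dimethyloxirane-2-carboxylic acid
Conditions: RuCl3 (cat.), NaIO4, MeCN/EtOAc/H2O, rt
Reagents that add atoms: water, O
Why: RuO4-catalysed oxidation of the primary alcohol to the acid with periodate as terminal oxidant, the usual route from 2,3-epoxy alcohols to glycidic acids; the epoxide and both centres are untouched (the C2 label changes only through CIP priorities).

Step 26
Reactants: 29 macrocyclic alcohol; 33 (2S,3S)-2,3-dimethyloxirane-2-carboxylic acid
Product: 34 CNP0258430.1, (4Z,6S,7R,8S,10S)-6-{[(2S,3S)-2,3-dimethyloxiran-2-yl]carbonyloxy}-1-oxo-3,10-epoxygermacra-2,4,11(13)-trien-12,8-olide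
Conditions: 33, 2,4,6-trichlorobenzoyl chloride, Et3N, THF, rt; then 29, DMAP, toluene, rt
Reagents that add atoms: none
Why: Yamaguchi esterification: the mixed anhydride acylates the hindered C6 hydroxyl under DMAP catalysis with retention at C6; the acid has a quaternary α-carbon and cannot epimerise, and the conditions spare the methylene lactone and the epoxide.

## Compound list

1 | (S)-citramalic acid | C[C@](O)(CC(=O)O)C(=O)O | starting material
2 | (2S)-2-methylbutane-1,2,4-triol | C[C@](O)(CCO)CO | intermediate
3 | 2-[(4S)-2,2,4-trimethyl-1,3-dioxolan-4-yl]ethan-1-ol | C[C@]1(CCO)COC(C)(C)O1 | intermediate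
4 | 2-[(4S)-2,2,4-trimethyl-1,3-dioxolan-4-yl]acetaldehyde | C[C@]1(CC=O)COC(C)(C)O1 | intermediate
5 | (4R)-4-benzyl-1,3-oxazolidin-2-one | O=C1N[C@H](Cc2ccccc2)CO1 | starting material
6 | methyl 4-chloro-4-oxobutanoate | COC(=O)CCC(Cl)=O | starting material
7 | methyl 4-[(4R)-4-benzyl-2-oxo-1,3-oxazolidin-3-yl]-4-oxobutanoate | COC(=O)CCC(=O)N1[C@H](Cc2ccccc2)COC1=O | intermediate
8 | methyl (3R,4S)-3-{[(4R)-4-benzyl-2-oxo-1,3-oxazolidin-3-yl]carbonyl}-4-hydroxy-5-[(4S)-2,2,4-trimethyl-1,3-dioxolan-4-yl]pentanoate (syn-aldol hydroxy ester, not isolated) | COC(=O)C[C@H]([C@@H](O)C[C@@]1(C)COC(C)(C)O1)C(=O)N1[C@H](Cc2ccccc2)COC1=O | intermediate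
9 | (4R)-4-benzyl-3-{[(2S,3R)-5-oxo-2-{[(4S)-2,2,4-trimethyl-1,3-dioxolan-4-yl]methyl}oxolan-3-yl]carbonyl}-1,3-oxazolidin-2-one | O=C(N1[C@H](Cc2ccccc2)COC1=O)[C@@H]1CC(=O)O[C@H]1C[C@@]1(C)COC(C)(C)O1 | intermediate
10 | (2S,3R)-5-oxo-2-{[(4S)-2,2,4-trimethyl-1,3-dioxolan-4-yl]methyl}oxolane-3-carboxylic acid | OC(=O)[C@@H]1CC(=O)O[C@H]1C[C@@]1(C)COC(C)(C)O1 | intermediate
11 | (4S,5S)-4-(hydroxymethyl)-5-{[(4S)-2,2,4-trimethyl-1,3-dioxolan-4-yl]methyl}oxolan-2-one | OC[C@@H]1CC(=O)O[C@H]1C[C@@]1(C)COC(C)(C)O1 | intermediate
12 | (4S,5S)-4-({[tert-butyl(diphenyl)silyl]oxy}methyl)-5-{[(4S)-2,2,4-trimethyl-1,3-dioxolan-4-yl]methyl}oxolan-2-one | CC(C)(C)[Si](c1ccccc1)(c1ccccc1)OC[C@@H]1CC(=O)O[C@H]1C[C@@]1(C)COC(C)(C)O1 | intermediate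
13 | (4S,5S)-4-({[tert-butyl(diphenyl)silyl]oxy}methyl)-5-[(2S)-2,3-dihydroxy-2-methylpropyl]oxolan-2-one | CC(C)(C)[Si](c1ccccc1)(c1ccccc1)OC[C@@H]1CC(=O)O[C@H]1C[C@](C)(O)CO | intermediate
14 | (2S)-3-[(2S,3S)-3-({[tert-butyl(diphenyl)silyl]oxy}methyl)-5-oxooxolan-2-yl]-2-hydroxy-2-methylpropanal | CC(C)(C)[Si](c1ccccc1)(c1ccccc1)OC[C@@H]1CC(=O)O[C@H]1C[C@](C)(O)C=O | intermediate
15 | propargyl alcohol | C#CCO | starting material
16 | (2Z)-3-iodo-2-methylprop-2-en-1-ol | OC/C(C)=C\I | intermediate
17 | (2Z)-3-iodo-2-methylprop-2-enal | O=C/C(C)=C\I | intermediate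
18 | (1Z)-1-iodo-2-methylbut-1-en-3-yne | C#C/C(C)=C\I | intermediate
19 | (4S,5S)-4-({[tert-butyl(diphenyl)silyl]oxy}methyl)-5-[(2S,3RS,6Z)-2,3-dihydroxy-7-iodo-2,6-dimethylhept-6-en-4-yn-1-yl]oxolan-2-one | CC(C)(C)[Si](c1ccccc1)(c1ccccc1)OC[C@@H]1CC(=O)O[C@H]1C[C@](C)(O)C(O)C#C/C(C)=C\I | intermediate
20 | (4S,5S)-4-({[tert-butyl(diphenyl)silyl]oxy}methyl)-5-[(2S,6Z)-2-hydroxy-7-iodo-2,6-dimethyl-3-oxohept-6-en-4-yn-1-yl]oxolan-2-one | CC(C)(C)[Si](c1ccccc1)(c1ccccc1)OC[C@@H]1CC(=O)O[C@H]1C[C@](C)(O)C(=O)C#C/C(C)=C\I | intermediate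
21 | (4S,5S)-4-({[tert-butyl(diphenyl)silyl]oxy}methyl)-5-({(2S)-5-[(1Z)-1-iodoprop-1-en-2-yl]-2-methyl-3-oxo-2,3-dihydrofuran-2-yl}methyl)oxolan-2-one | CC(C)(C)[Si](c1ccccc1)(c1ccccc1)OC[C@@H]1CC(=O)O[C@H]1C[C@]1(C)OC(=CC1=O)/C(C)=C\I | intermediate
22 | (4S,5S)-4-(hydroxymethyl)-5-({(2S)-5-[(1Z)-1-iodoprop-1-en-2-yl]-2-methyl-3-oxo-2,3-dihydrofuran-2-yl}methyl)oxolan-2-one | OC[C@@H]1CC(=O)O[C@H]1C[C@]1(C)OC(=CC1=O)/C(C)=C\I | intermediate
23 | (2S,3R)-2-({(2S)-5-[(1Z)-1-iodoprop-1-en-2-yl]-2-methyl-3-oxo-2,3-dihydrofuran-2-yl}methyl)-5-oxooxolane-3-carbaldehyde | O=C[C@@H]1CC(=O)O[C@H]1C[C@]1(C)OC(=CC1=O)/C(C)=C\I | intermediate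
24 | (4Z,6S,7S,8S,10S)-6-hydroxy-1-oxo-3,10-epoxygermacra-2,4-dien-12,8-olide | O=C1O[C@H]2C[C@]3(C)OC(=CC3=O)/C(C)=C\[C@H](O)[C@@H]2C1 | intermediate
25 | (4Z,6S,7R,8S,10S)-1-oxo-6-(triethylsilyloxy)-3,10-epoxygermacra-2,4-dien-12,8-olide | O=C1O[C@H]2C[C@]3(C)OC(=CC3=O)/C(C)=C\[C@H](O[Si](CC)(CC)CC)[C@@H]2C1 | intermediate
26 | (4Z,6S,7R,8S,10S,11RS)-13-(dimethylamino)-1-oxo-6-(triethylsilyloxy)-3,10-epoxygermacra-2,4-dien-12,8-olide (Mannich base, not isolated) | CN(C)CC1C(=O)O[C@H]2C[C@]3(C)OC(=CC3=O)/C(C)=C\[C@H](O[Si](CC)(CC)CC)[C@H]12 | intermediate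
27 | N-methyl iodide of 26, 13-(trimethylammonio) compound (methiodide, not isolated) | C[N+](C)(C)CC1C(=O)O[C@H]2C[C@]3(C)OC(=CC3=O)/C(C)=C\[C@H](O[Si](CC)(CC)CC)[C@H]12.[I-] | intermediate
28 | (4Z,6S,7R,8S,10S)-1-oxo-6-(triethylsilyloxy)-3,10-epoxygermacra-2,4,11(13)-trien-12,8-olide | C=C1C(=O)O[C@H]2C[C@]3(C)OC(=CC3=O)/C(C)=C\[C@H](O[Si](CC)(CC)CC)[C@H]12 | intermediate
29 | (4Z,6S,7S,8S,10S)-6-hydroxy-1-oxo-3,10-epoxygermacra-2,4,11(13)-trien-12,8-olide | C=C1C(=O)O[C@H]2C[C@]3(C)OC(=CC3=O)/C(C)=C\[C@H](O)[C@H]12 | intermediate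
30 | angelic acid | C/C=C(/C)C(=O)O | starting material
31 | (2Z)-2-methylbut-2-en-1-ol | C/C=C(/C)CO | intermediate
32 | [(2R,3S)-2,3-dimethyloxiran-2-yl]methanol | OC[C@@]1(C)O[C@H]1C | intermediate
33 | (2S,3S)-2,3-dimethyloxirane-2-carboxylic acid | OC(=O)[C@@]1(C)O[C@H]1C | intermediate
34 | CNP0258430.1, (4Z,6S,7R,8S,10S)-6-{[(2S,3S)-2,3-dimethyloxiran-2-yl]carbonyloxy}-1-oxo-3,10-epoxygermacra-2,4,11(13)-trien-12,8-olide | C=C1C(=O)O[C@H]2C[C@]3(C)OC(=CC3=O)/C(C)=C\[C@H](OC(=O)[C@@]3(C)O[C@H]3C)[C@H]12 | target

## Step count and weakest steps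

Total: 26 steps. Longest linear sequence: 19 steps (1–3, 5–10, 14–22, 26) from (S)-citramalic acid. Side branches: step 4 (imide), steps 11–13 (iodoenyne), steps 23–25 (epoxy acid).

**Step 19 (key step).** The most likely failure is poor facial selectivity at the aldehyde, since the C6 induction rests on a conformational argument for a strained transition state. Intermolecular coupling may also overtake a slow closure. The β-acyloxy aldehyde may eliminate or epimerise at C7 before it is trapped, and the alkenyl metal may partly lose its Z geometry. Fallback for the stereochemical problem: the closure of 23 is run as planned and the epimeric alcohol (4Z,6R,7S,8S,10S)-6-hydroxy-1-oxo-3,10-epoxygermacra-2,4-dien-12,8-olide F1 is taken on. A Mitsunobu reaction with chloroacetic acid (PPh3, DIAD, toluene, 0 °C) inverts C6 and gives (4Z,6S,7R,8S,10S)-6-(chloroacetoxy)-1-oxo-3,10-epoxygermacra-2,4-dien-12,8-olide F2. Thiourea and NaHCO3 in ethanol then remove the chloroacetyl group under near-neutral conditions. This sets out from 23 and returns to the route at 24.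

**Step 21.** Enolisation may not be selective. Deprotonation at C6 (the vinylogous position of the dienone) would destroy that centre, and the C11 enolate may add across the ring to the furanone. Fallback: methylenate before the ring exists, when there is neither a C6 centre nor a transannular acceptor. Furanone 21 is treated with LDA and CH2=NMe2+ I− to give the Mannich base (3RS,4S,5S)-4-({[tert-butyl(diphenyl)silyl]oxy}methyl)-3-[(dimethylamino)methyl]-5-({(2S)-5-[(1Z)-1-iodoprop-1-en-2-yl]-2-methyl-3-oxo-2,3-dihydrofuran-2-yl}methyl)oxolan-2-one F3. MeI gives its methiodide F4 and NaHCO3 the 3-methylidene lactone silyl ether F5. HF·pyridine gives the 3-methylidene hydroxymethyl lactone F6, and buffered Dess–Martin oxidation the 4-methylidene-5-oxooxolane-3-carbaldehyde F7. CrCl2/NiCl2 closure of F7 as in step 19 gives 29 directly. This sets out from 21, returns at 29 and saves steps 20 and 22, at the price of a more acidic H7 in F7.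

**Step 14.** The unprotected α-hydroxy aldehyde may self-condense or undergo α-ketol rearrangement before it is attacked. The acetylide may attack the lactone, and the volatile, light-sensitive iodoenyne may lose iodide to base. Fallback: reverse the roles of the partners, so that 18 is not needed. Aldehyde 14 is homologated with dimethyl (1-diazo-2-oxopropyl)phosphonate and K2CO3 in MeOH to (4S,5S)-4-({[tert-butyl(diphenyl)silyl]oxy}methyl)-5-[(2S)-2-hydroxy-2-methylbut-3-yn-1-yl]oxolan-2-one F8. Its lithium acetylide (LiHMDS, 2.2 equiv, THF, −78 °C) adds to iodoenal 17 to give the ynediol (4S,5S)-4-({[tert-butyl(diphenyl)silyl]oxy}methyl)-5-[(2S,5RS,6Z)-2,5-dihydroxy-7-iodo-2,6-dimethylhept-6-en-3-yn-1-yl]oxolan-2-one F9. MnO2 oxidises the doubly activated carbinol to the 4-hydroxy ynone (4S,5S)-4-({[tert-butyl(diphenyl)silyl]oxy}methyl)-5-[(2S,6Z)-2-hydroxy-7-iodo-2,6-dimethyl-5-oxohept-6-en-3-yn-1-yl]oxolan-2-one F10. Hydration–cyclodehydration catalysed by Ph3PAuCl/AgOTf in wet toluene, the classical route from 4-hydroxy-2-ynones to 3(2H)-furanones, gives 21. This sets out from 14 and returns at 21.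

**Step 24.** Epoxidation of a cis-trisubstituted allylic alcohol is slow and may be only moderately enantioselective, and the small water-soluble epoxy alcohol is easily lost on work-up. Fallback: give up the asymmetric epoxidation. Angelic acid 30 is epoxidised directly with mCPBA (CH2Cl2, reflux), which is cis-specific and gives the racemic acid, that is 33 together with its enantiomer (2R,3R)-2,3-dimethyloxirane-2-carboxylic acid F11. Alcohol 29 is acylated with the racemate under the conditions of step 26, and 34 is separated by chromatography from its diastereomer, the (2R,3R)-epoxy ester F12. This sets out from 30 and returns at 34.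

## Further compounds

F1 | step 19 | (4Z,6R,7S,8S,10S)-6-hydroxy-1-oxo-3,10-epoxygermacra-2,4-dien-12,8-olide | O=C1O[C@H]2C[C@]3(C)OC(=CC3=O)/C(C)=C\[C@@H](O)[C@@H]2C1
F2 | step 19 | (4Z,6S,7R,8S,10S)-6-(chloroacetoxy)-1-oxo-3,10-epoxygermacra-2,4-dien-12,8-olide | O=C1O[C@H]2C[C@]3(C)OC(=CC3=O)/C(C)=C\[C@H](OC(=O)CCl)[C@@H]2C1
F3 | step 21 | (3RS,4S,5S)-4-({[tert-butyl(diphenyl)silyl]oxy}methyl)-3-[(dimethylamino)methyl]-5-({(2S)-5-[(1Z)-1-iodoprop-1-en-2-yl]-2-methyl-3-oxo-2,3-dihydrofuran-2-yl}methyl)oxolan-2-one | CC(C)(C)[Si](c1ccccc1)(c1ccccc1)OC[C@@H]1C(CN(C)C)C(=O)O[C@H]1C[C@]1(C)OC(=CC1=O)/C(C)=C\I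
F4 | step 21 | N-methyl iodide (methiodide) of F3 | CC(C)(C)[Si](c1ccccc1)(c1ccccc1)OC[C@@H]1C(C[N+](C)(C)C)C(=O)O[C@H]1C[C@]1(C)OC(=CC1=O)/C(C)=C\I.[I-]
F5 | step 21 | (4S,5S)-4-({[tert-butyl(diphenyl)silyl]oxy}methyl)-5-({(2S)-5-[(1Z)-1-iodoprop-1-en-2-yl]-2-methyl-3-oxo-2,3-dihydrofuran-2-yl}methyl)-3-methylideneoxolan-2-one | CC(C)(C)[Si](c1ccccc1)(c1ccccc1)OC[C@@H]1C(=C)C(=O)O[C@H]1C[C@]1(C)OC(=CC1=O)/C(C)=C\I
F6 | step 21 | (4S,5S)-4-(hydroxymethyl)-5-({(2S)-5-[(1Z)-1-iodoprop-1-en-2-yl]-2-methyl-3-oxo-2,3-dihydrofuran-2-yl}methyl)-3-methylideneoxolan-2-one | OC[C@@H]1C(=C)C(=O)O[C@H]1C[C@]1(C)OC(=CC1=O)/C(C)=C\I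
F7 | step 21 | (2S,3R)-2-({(2S)-5-[(1Z)-1-iodoprop-1-en-2-yl]-2-methyl-3-oxo-2,3-dihydrofuran-2-yl}methyl)-4-methylidene-5-oxooxolane-3-carbaldehyde | O=C[C@@H]1C(=C)C(=O)O[C@H]1C[C@]1(C)OC(=CC1=O)/C(C)=C\I
F8 | step 14 | (4S,5S)-4-({[tert-butyl(diphenyl)silyl]oxy}methyl)-5-[(2S)-2-hydroxy-2-methylbut-3-yn-1-yl]oxolan-2-one | CC(C)(C)[Si](c1ccccc1)(c1ccccc1)OC[C@@H]1CC(=O)O[C@H]1C[C@](C)(O)C#C
F9 | step 14 | (4S,5S)-4-({[tert-butyl(diphenyl)silyl]oxy}methyl)-5-[(2S,5RS,6Z)-2,5-dihydroxy-7-iodo-2,6-dimethylhept-6-en-3-yn-1-yl]oxolan-2-one | CC(C)(C)[Si](c1ccccc1)(c1ccccc1)OC[C@@H]1CC(=O)O[C@H]1C[C@](C)(O)C#CC(O)/C(C)=C\I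
F10 | step 14 | (4S,5S)-4-({[tert-butyl(diphenyl)silyl]oxy}methyl)-5-[(2S,6Z)-2-hydroxy-7-iodo-2,6-dimethyl-5-oxohept-6-en-3-yn-1-yl]oxolan-2-one | CC(C)(C)[Si](c1ccccc1)(c1ccccc1)OC[C@@H]1CC(=O)O[C@H]1C[C@](C)(O)C#CC(=O)/C(C)=C\I
F11 | step 24 | (2R,3R)-2,3-dimethyloxirane-2-carboxylic acid | OC(=O)[C@]1(C)O[C@@H]1C
F12 | step 24 | (4Z,6S,7R,8S,10S)-6-{[(2R,3R)-2,3-dimethyloxiran-2-yl]carbonyloxy}-1-oxo-3,10-epoxygermacra-2,4,11(13)-trien-12,8-olide | C=C1C(=O)O[C@H]2C[C@]3(C)OC(=CC3=O)/C(C)=C\[C@H](OC(=O)[C@]3(C)O[C@@H]3C)[C@H]12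
A1 | alternative 1 | thirteen-membered enyne ether (oxygen between C6 and C13, trans C7=C11 in the ring, C8 OMOM, C10 OTES, C1 dimethyl ketal, C12 OPMB) | C/C1=C/COC/C(COCc2ccc(OC)cc2)=C/[C@@H](OCOC)C[C@](C)(O[Si](CC)(CC)CC)C(OC)(OC)C#C1
A2 | alternative 1 | ten-membered enynol with C6 hydroxyl and C11=C13 methylene branch on C7 | COCO[C@H]1C[C@](C)(O[Si](CC)(CC)CC)C(OC)(OC)C#C/C(C)=C\[C@H](O)[C@@H]1C(=C)COCc1ccc(OC)cc1
A3 | alternative 2 | trans-1,10-epoxy-3-oxo-6-(tert-butyldimethylsilyloxy)germacra-4,11(13)-dien-12,8-olide | C=C1C(=O)O[C@H]2C[C@@]3(C)O[C@@H]3CC(=O)/C(C)=C\[C@H](O[Si](C)(C)C(C)(C)C)[C@H]12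
A4 | alternative 2 | oxygen-bridged dihydrofuranol (3,10-epoxy enol ether with C1 hydroxyl) | C=C1C(=O)O[C@H]2C[C@]3(C)OC(=C[C@H]3O)/C(C)=C\[C@H](O[Si](C)(C)C(C)(C)C)[C@H]12
A5 | alternative 3 | lactone-fused cyclooct-2-enone with 1-propynyl ether on C10 and silyloxy group on C6 | O=C1O[C@H]2C[C@](C)(OC#CC)C(=O)/C=C\[C@H](O[Si](C)(C)C(C)(C)C)[C@@H]2C1
A6 | alternative 3 | tetracyclic cyclobutene photoadduct | O=C1O[C@H]2C[C@]3(C)OC4=C(C)[C@@H]([C@@H]4C3=O)[C@H](O[Si](C)(C)C(C)(C)C)[C@@H]2C1
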